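**Retrosynthetic overview**
- The usual plan (aldol condensation to the chalcone-type enone, hydrogenation, acylation of an O-protected resorcinol, late chlorination, deprotection) is set aside; this route uses no protecting groups.
- Last bond: aryl–C(=O), by acylating a symmetrical 2-alkylresorcinol with 4,5-dichloropyrrole-2-carboxylic acid; its two activated ring carbons are equivalent, so only one monoketone can form.
- Key step: the resorcinol ring is created from a 2-alkylcyclohexane-1,3-dione by SO2Cl2, which chlorinates the pyrrole twice and the dione C2 once; an HCl-promoted chloride shift and loss of HCl then aromatise, so chlorination is complete before a phenol exists.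
- The dione–pyrrole ketone comes from C2-acylation of pyrrole (as its magnesium salt) by an enol lactone made from cyclohexane-1,3-dione and acrylic acid.
- Ring order: the cyclohexanedione ring is bought, the dihydropyranone ring is closed (step 1) and opened again (step 2), the benzene ring is formed by aromatisation (step 3); both pyrrole rings are bought intact.

Assumption: the target has no stereocentre (it is achiral), so the "single enantiomer" is simply the constitution given and no stereocontrol is needed.

**Route**

Step 1
Reactants: 1 cyclohexane-1,3-dione; 2 acrylic acid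
Product: 4 3,4,7,8-tetrahydro-2H-chromene-2,5(6H)-dione, via 3-(2,6-dioxocyclohexyl)propanoic acid 3 (not isolated)
Conditions: 2 (1.5 equiv), p-TsOH·H2O (5 mol %), 4-methoxyphenol (0.5 mol %), xylene, 140 °C, Dean–Stark, 12 h
Reagents that add atoms: none
Why: Michael addition of the dione enol (C2 is its only nucleophilic carbon, which fixes the later 2-position of the resorcinol) to acrylic acid, followed by acid-catalysed enol lactonisation driven by azeotropic removal of water; this is a tandem Michael addition–lactonisation of a cyclic 1,3-dione, and no stereocentre is formed.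

Step 2
Reactants: 4 3,4,7,8-tetrahydro-2H-chromene-2,5(6H)-dione; 5 1H-pyrrole
Product: 7 2-[3-oxo-3-(1H-pyrrol-2-yl)propyl]cyclohexane-1,3-dione, via pyrrol-1-ylmagnesium bromide 6 (not isolated)
Conditions: 5 (2.3 equiv), EtMgBr (2.2 equiv), Et2O–toluene, 0 °C, 30 min; then 4, −40 °C to 20 °C, 3 h; aq. HCl (1 mol/L) quench
Reagents that add atoms: none
Why: Oddo-type C2-acylation of a pyrrolylmagnesium halide by an activated ester, here extended to an enol lactone (a vinylogous mixed anhydride whose leaving group is the dione enolate); any N-acylpyrrole can be returned by that enolate, whereas the C-acyl product is held as its magnesium pyrrolide, which is why two equivalents of 6 are used.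

Step 3
Reactants: 7 2-[3-oxo-3-(1H-pyrrol-2-yl)propyl]cyclohexane-1,3-dione
Product: 10 1-(4,5-dichloro-1H-pyrrol-2-yl)-3-(2,6-dihydroxyphenyl)propan-1-one, via 2-chloro triketone 8 (not isolated), via 4-chloro enol 9 (not isolated)
Conditions: SO2Cl2 (3.05 equiv), CH2Cl2, −20 °C to 0 °C, 2 h; evaporate; then HCl (4 mol/L in dioxane, 0.5 equiv), DMF, 90 °C, 3 h
Reagents that add atoms: sulfuryl chloride, O=S(=O)(Cl)Cl
Why: Proposed new method: SO2Cl2 chlorinates the 2-acylpyrrole at C4 and C5 (the established pattern for 2-acylpyrroles) and the enolised dione at C2 to give 8; on heating with HCl in DMF the tertiary chloride shifts to C4 through the dienol (9, racemic, its stereocentre is lost at once) and HCl is eliminated to give the phenol tautomer, so the aromatic ring appears only after the chlorinating agent is used up; the closest known reactions are the SO2Cl2 dichlorination of 2-acylpyrroles and the chlorination–dehydrochlorination of 2-alkylcyclohexane-1,3-diones to 2-alkylresorcinols, combined here in one pot.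

Step 4
Reactants: 10 1-(4,5-dichloro-1H-pyrrol-2-yl)-3-(2,6-dihydroxyphenyl)propan-1-one; 11 4,5-dichloro-1H-pyrrole-2-carboxylic acid
Product: 13 dihydrotetrachlorizine, via 4,5-dichloro-1H-pyrrole-2-carbonyl chloride 12 (not isolated)
Conditions: 11 (1.05 equiv), (COCl)2 (1.2 equiv), DMF (cat.), CH2Cl2, 20 °C, 2 h, evaporate; then 10, AlCl3 (3.5 equiv), 1,2-dichloroethane, 0 °C to 50 °C, 6 h; aq. HCl (1 mol/L) quench
Reagents that add atoms: none
Why: Friedel–Crafts acylation of a resorcinol by an acid chloride made in the flask; the two activated ring carbons of 10 (each ortho to one OH and para to the other) are equivalent by symmetry so only one monoketone can form, the first acyl group slows a second acylation, and both dichloropyrrole rings are too electron-poor to be acylated.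

**Compound list**
1 | cyclohexane-1,3-dione | O=C1CCCC(=O)C1 | starting material
2 | acrylic acid (prop-2-enoic acid) | C=CC(=O)O | starting material
3 | 3-(2,6-dioxocyclohexyl)propanoic acid | O=C(O)CCC1C(=O)CCCC1=O | intermediate
4 | 3,4,7,8-tetrahydro-2H-chromene-2,5(6H)-dione | O=C1CCC2=C(CCCC2=O)O1 | intermediate
5 | 1H-pyrrole | c1cc[nH]c1 | starting material
6 | pyrrol-1-ylmagnesium bromide | Br[Mg]n1cccc1 | intermediate
7 | 2-[3-oxo-3-(1H-pyrrol-2-yl)propyl]cyclohexane-1,3-dione | O=C(CCC1C(=O)CCCC1=O)c1ccc[nH]1 | intermediate
8 | 2-chloro-2-[3-(4,5-dichloro-1H-pyrrol-2-yl)-3-oxopropyl]cyclohexane-1,3-dione | O=C(CCC1(Cl)C(=O)CCCC1=O)c1cc(Cl)c(Cl)[nH]1 | intermediate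
9 | racemic 4-chloro-2-[3-(4,5-dichloro-1H-pyrrol-2-yl)-3-oxopropyl]-3-hydroxycyclohex-2-en-1-one | O=C(CCC1=C(O)C(Cl)CCC1=O)c1cc(Cl)c(Cl)[nH]1 | intermediate
10 | 1-(4,5-dichloro-1H-pyrrol-2-yl)-3-(2,6-dihydroxyphenyl)propan-1-one | O=C(CCc1c(O)cccc1O)c1cc(Cl)c(Cl)[nH]1 | intermediate
11 | 4,5-dichloro-1H-pyrrole-2-carboxylic acid | O=C(O)c1cc(Cl)c(Cl)[nH]1 | starting material
12 | 4,5-dichloro-1H-pyrrole-2-carbonyl chloride | O=C(Cl)c1cc(Cl)c(Cl)[nH]1 | intermediate
13 | dihydrotetrachlorizine, 1-(4,5-dichloro-1H-pyrrol-2-yl)-3-[3-(4,5-dichloro-1H-pyrrole-2-carbonyl)-2,6-dihydroxyphenyl]propan-1-one (achiral) | O=C(CCc1c(O)ccc(C(=O)c2cc(Cl)c(Cl)[nH]2)c1O)c1cc(Cl)c(Cl)[nH]1 | target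

**Step count and risks**
Total step count: 4. Longest linear sequence: 4 steps (1 → 4 → 7 → 10 → 13); pyrrole 5 and acid 11 are bought.

Most likely to fail, step 3. The risks are a third chlorination of the pyrrole, chlorine being passed from the chloro-dione to the newly formed resorcinol, and ring cleavage of 8. The fallback sets out from 7 and comes back at 10; it separates aromatisation from chlorination and masks the phenols. Compound 7 is dehydrogenated with 10% Pd/C in refluxing diglyme under a nitrogen sweep to 3-(2,6-dihydroxyphenyl)-1-(1H-pyrrol-2-yl)propan-1-one F1. Both phenols are then acetylated with Ac2O in pyridine to give 2-[3-oxo-3-(1H-pyrrol-2-yl)propyl]-1,3-phenylene diacetate F2. The pyrrole is dichlorinated with SO2Cl2 (2.05 equiv, CH2Cl2, 0 °C) to 2-[3-(4,5-dichloro-1H-pyrrol-2-yl)-3-oxopropyl]-1,3-phenylene diacetate F3. The acetates are removed with K2CO3 in MeOH to give 10.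

Second, step 2. The risks are N-acylation, attack at the ring ketone or the enol carbon of the lactone instead of the lactone carbonyl, and some C3-acylation. The fallback sets out from 5 (through 6), uses 1 as partner, and comes back at 7; it builds the chain in the opposite sense, by Michael addition. Compound 6 is acylated with 3-chloropropanoyl chloride in toluene at −40 °C to give 3-chloro-1-(1H-pyrrol-2-yl)propan-1-one F4. With Et3N in MeCN at 20 °C, F4 loses HCl to 1-(1H-pyrrol-2-yl)prop-2-en-1-one F5, which is formed in the flask and trapped at once by the enolate of 1 through C2 to give 7. Et3N is too weak to deprotonate the pyrrole N–H, so ring closure on nitrogen should not compete.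

Third, step 4. The risks are O-acylation without migration, decomposition of the N–H acid chloride, and cyclisation of a phenol onto the side-chain ketone under AlCl3. The fallback sets out from 10 and comes back at 13; it makes the aryl ester on purpose and moves the acyl group photochemically. Compound 10 (slight excess) is coupled with 11 (EDC·HCl, DMAP cat., CH2Cl2) to give 2-[3-(4,5-dichloro-1H-pyrrol-2-yl)-3-oxopropyl]-3-hydroxyphenyl 4,5-dichloro-1H-pyrrole-2-carboxylate F6. A photo-Fries rearrangement (hν 300 nm, degassed MeCN) then transfers the acyl group to carbon; ortho and para migration end at equivalent ring carbons, so both give 13.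

**Further compounds**
F1 | step 3 | 3-(2,6-dihydroxyphenyl)-1-(1H-pyrrol-2-yl)propan-1-one | O=C(CCc1c(O)cccc1O)c1ccc[nH]1
F2 | step 3 | 2-[3-oxo-3-(1H-pyrrol-2-yl)propyl]-1,3-phenylene diacetate | CC(=O)Oc1cccc(OC(C)=O)c1CCC(=O)c1ccc[nH]1
F3 | step 3 | 2-[3-(4,5-dichloro-1H-pyrrol-2-yl)-3-oxopropyl]-1,3-phenylene diacetate | CC(=O)Oc1cccc(OC(C)=O)c1CCC(=O)c1cc(Cl)c(Cl)[nH]1
F4 | step 2 | 3-chloro-1-(1H-pyrrol-2-yl)propan-1-one | O=C(CCCl)c1ccc[nH]1
F5 | step 2 | 1-(1H-pyrrol-2-yl)prop-2-en-1-one | C=CC(=O)c1ccc[nH]1
F6 | step 4 | 2-[3-(4,5-dichloro-1H-pyrrol-2-yl)-3-oxopropyl]-3-hydroxyphenyl 4,5-dichloro-1H-pyrrole-2-carboxylate | O=C(CCc1c(O)cccc1OC(=O)c1cc(Cl)c(Cl)[nH]1)c1cc(Cl)c(Cl)[nH]1
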